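**Retrosynthetic overview**

1. Atom names used below: seven-membered ring C1 (tertiary carbinol, crotonoyl) – C5 (CH–O-isovaleryl) – C6 (CH–O of the lactone) – C7 – C8 (CH2) – C9 (C=O) – C10 (CH–CH3); lactone C11(=C13H2)–C12(=O); side chain C2(=O)–C3=C4–C15.
2. Late disconnections: C2–C3 by acyl cross-coupling of a C2 thioester; C1–OH and C10–H by epoxidation and reductive opening of a C10=C1 ene-keto thioester; C13 by α-methylenation; C9=O, C8H2 and free C5–OH by eliminative opening of a C5–O–C8 oxygen bridge.
3. Key disconnection: C8–C9 and C1–C5 in one [4+3] cycloaddition (cyclopropanation, then Cope rearrangement) of a rhodium vinylcarbene (C9–C10–C1, acyl carbon C2 on C1, silyloxy on C9) with a furan (C5–C6–C7–C8).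
4. Enabling feature: C5–C6–C7–C8 carry O on C5, O on C6 and the acetate carbon C11 on C7, while C8 is a CH2 beside the C9 ketone. They therefore map onto a 3-methoxy-4-(carboxymethyl)furan whose ring oxygen stays on C5 and leaves C8 by elimination towards C9; the cis lactone and the trans C5/C6 oxygens follow from reagent delivery to the exo face of the 8-oxabicyclo[3.2.1]octane.
5. Ring order: furan (from 3,4-dibromofuran) → seven-membered carbocycle as the oxygen-bridged bicycle (step 7) → γ-lactone (step 8) → bridge opened to the monocyclic cycloheptene (step 9).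

Key step: step 7

Assumption: the enantiomer of Rh2(PTAD)4 (dirhodium tetrakis[(1-adamantyl)(N-phthalimido)acetate]) that gives the bridgehead configuration drawn for 10 is chosen by trial.

Convention: exo is the face of the oxygen bridge, endo the opposite face.

**Route**

Step 1
Reactants: 1 3,4-dibromofuran
Product: 2 3-bromo-4-methoxyfuran
Conditions: NaOMe, CuBr (10 mol %), MeOH/DMF, 100 °C, stopped at mono-substitution
Reagents that add atoms: sodium methoxide, [Na+].[O-]C
Why: Copper-catalysed Ullmann-type methoxylation of a heteroaryl bromide, in which the first methoxy group makes the ring more electron-rich so that the second C–Br bond should exchange more slowly.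

Step 2
Reactants: 2 3-bromo-4-methoxyfuran
Product: 3 ethyl 2-(4-methoxyfuran-3-yl)acetate
Conditions: BrZnCH2CO2Et, Pd2(dba)3 (cat.), P(t-Bu)3, THF, rt to 50 °C
Reagents that add atoms: (2-ethoxy-2-oxoethyl)zinc bromide, CCOC(=O)C[Zn]Br
Why: Palladium-catalysed coupling of a zinc ester enolate (Reformatsky reagent, Negishi type) with the heteroaryl bromide under base-free conditions that the alkoxyfuran should tolerate.

Step 3
Reactants: 4 ethyl (E)-3-methyl-4-oxobut-2-enoate
Product: 5 ethyl 3-methyl-4-oxobutanoate (racemic)
Conditions: H2 (1 atm), Pd/C, EtOAc, rt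
Reagents that add atoms: none
Why: Catalytic hydrogenation should saturate only the conjugated C=C; the new stereocentre is racemic and without consequence because this carbon (C10) becomes sp2 again in step 4.

Step 4
Reactants: 5 ethyl 3-methyl-4-oxobutanoate
Product: 6 ethyl (E)-3-methyl-4-(triisopropylsilyloxy)but-3-enoate
Conditions: TIPSOTf, Et3N, CH2Cl2, 0 °C to rt
Reagents that add atoms: triisopropylsilyl trifluoromethanesulfonate, CC(C)[Si](C(C)C)(C(C)C)OS(=O)(=O)C(F)(F)F
Why: Silyl triflate/amine enol silylation of the α-branched aldehyde; no stereocentre is formed, and the (E)-enol ether (silyloxy cis to methyl) is expected to be favoured sterically and separable from any (Z)-isomer.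

Step 5
Reactants: 6 ethyl (E)-3-methyl-4-(triisopropylsilyloxy)but-3-enoate
Product: 7 S-ethyl (E)-3-methyl-4-(triisopropylsilyloxy)but-3-enethioate
Conditions: AlMe3, EtSH (gives Me2AlSEt), CH2Cl2, 0 °C to rt
Reagents that add atoms: ethanethiol (delivered as Me2AlSEt), CCS
Why: Aluminium thiolate transthioesterification of an unhindered ester installs the acyl-coupling handle for step 15 and should leave the bulky silyl enol ether untouched.

Step 6
Reactants: 7 S-ethyl (E)-3-methyl-4-(triisopropylsilyloxy)but-3-enethioate
Product: 8 S-ethyl (E)-2-diazo-3-methyl-4-(triisopropylsilyloxy)but-3-enethioate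
Conditions: 4-acetamidobenzenesulfonyl azide, DBU, MeCN, 0 °C, used at once
Reagents that add atoms: 4-acetamidobenzenesulfonyl azide, CC(=O)Nc1ccc(cc1)S(=O)(=O)N=[N+]=[N-]
Why: Regitz diazo transfer to the methylene activated by the thioester and the vinyl group, the standard entry to vinyldiazo carbonyl compounds.

Step 7
Reactants: 3 ethyl 2-(4-methoxyfuran-3-yl)acetate; 8 S-ethyl (E)-2-diazo-3-methyl-4-(triisopropylsilyloxy)but-3-enethioate
Product: 10 oxygen-bridged cycloheptadiene thioester (8-oxabicyclo[3.2.1]octa-2,6-diene), via divinylcyclopropane 9 (not isolated)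
Conditions: Rh2(PTAD)4 (1 mol %, enantiomer giving the drawn cycloadduct), hexanes, −30 °C to rt, slow addition of 8 to 3 (2 equiv)
Reagents that add atoms: none
Why: Rh2(PTAD)4 turns 8 into a rhodium-bound vinylcarbene that cyclopropanates the enol-ether-like C5=C6 bond of furan 3 (new bond C1–C5) to give the cis-divinylcyclopropane 9, whose Cope rearrangement through the obligatory boat transition state forms C8–C9 and breaks C1–C6. The closest known reaction type is the rhodium-catalysed tandem cyclopropanation/Cope rearrangement (formal [4+3] cycloaddition) of vinyldiazoacetates with furans, which gives 8-oxabicyclo[3.2.1]octa-2,6-dienes. The seven-membered carbocycle is closed by the [3,3]-sigmatropic shift, the furan oxygen remaining as the C5–O–C8 bridge, and the transient three-membered ring by carbene transfer. The configuration at the bridgeheads C5 and C8 is set by the chiral carboxylate ligands, which select the furan face in the cyclopropanation, and is carried stereospecifically through the Cope step; the (E)-silyloxy group ends endo at C9, a centre that is erased in step 9. The step needs regiocontrol (carbene carbon to C5, vinyl terminus to C8) and chemoselectivity against zwitterionic [3+2] closure or furan ring opening. The methoxy group on C6 makes C5 the most nucleophilic α-carbon, the silyloxy donor on C9 switches off vinylogous carbene reactivity, and the non-polar solvent disfavours zwitterions.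

Step 8
Reactants: 10 oxygen-bridged cycloheptadiene thioester
Product: 13 tricyclic cis-lactone thioester, via ketone 11 (not isolated), via hydroxy ester 12 (not isolated)
Conditions: (CO2H)2, H2O/THF, 0 °C; then CeCl3·7H2O, NaBH4, MeOH, −40 °C; then PPTS, CH2Cl2, rt
Reagents that add atoms: water, O
Why: Mild acid hydrolysis of the enol ether should protonate C7 from the exo face (side chain endo), Luche reduction should deliver hydride to the C6 ketone from the same exo face (C6–O endo, hence trans to the C5 oxygen and cis to the C7 side chain), and the cis γ-hydroxy ester lactonises; the β-alkoxy ketone 11 is not isolated, to avoid epimerisation at C7 or β-elimination.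

Step 9
Reactants: 13 tricyclic cis-lactone thioester
Product: 14 monocyclic bis-silyl dienol ether (C5–OTMS and C8=C9–OTIPS)
Conditions: TMSOTf, Et3N, CH2Cl2, −78 °C to 0 °C
Reagents that add atoms: trimethylsilyl trifluoromethanesulfonate, C[Si](C)(C)OS(=O)(=O)C(F)(F)F
Why: Proposed new method: Et3N removes the exo γ-proton at C9 of the TMSOTf-activated enethioate to give a silyl thio-dienolate, whose electron push through C1=C10 expels the silylated bridging oxygen from C8 in a vinylogous E1cB (1,4-) elimination; the bridge oxygen ends as the C5 silyl ether and C8=C9 as the TIPS enol ether, so that C9 reaches the ketone level and C8 loses its oxygen without any redox reagent, while C5, C6 and C7 are untouched; the closest known reaction types are the TMSOTf/Et3N ring opening of 8-oxabicyclo[3.2.1]octan-3-ones through their silyl enol ethers and the base-induced 1,4-elimination of δ-alkoxy α,β-unsaturated esters.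

Step 10
Reactants: 14 monocyclic bis-silyl dienol ether
Product: 17 α-methylene lactone bis-silyl dienol ether, via Mannich base 15 (not isolated), via ammonium iodide 16 (not isolated)
Conditions: LiN(iPr)2, THF, −78 °C; CH2=NMe2+ I−, −78 °C to 0 °C; then MeI, THF, rt; then NaHCO3 (aq.), EtOAc
Reagents that add atoms: dimethylmethylideneammonium iodide, C=[N+](C)C.[I-]
Why: Eschenmoser α-methylenation (Mannich reaction of the lithium lactone enolate, N-methylation, Hofmann-type elimination); the lactone CH2 carries the only readily removable protons now that C9 is sp2, the push–pull TIPS dienol ether is a much poorer nucleophile than the lithium enolate, and no stereocentre remains at C11.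

Step 11
Reactants: 17 α-methylene lactone bis-silyl dienol ether
Product: 18 C5-hydroxy ene-keto thioester
Conditions: HF·pyridine, pyridine/THF, 0 °C
Reagents that add atoms: none
Why: Fluoride-mediated cleavage of both silyl groups, with protonation of the dienol ether at C8, should release the C9 ketone conjugated with C10=C1 and the free C5 hydroxyl without touching a stereocentre.

Step 12
Reactants: 18 C5-hydroxy ene-keto thioester
Product: 19 C5 isovalerate ene-keto thioester
Conditions: (Me2CHCH2CO)2O, Et3N, DMAP (cat.), CH2Cl2, 0 °C
Reagents that add atoms: 3-methylbutanoic anhydride, CC(C)CC(=O)OC(=O)CC(C)C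
Why: DMAP-catalysed acylation of the only free hydroxyl (secondary, C5) with retention, which also draws the open hydroxy enone out of any equilibrium with a bridged hemiketal and supplies the control element for step 13.

Step 13
Reactants: 19 C5 isovalerate ene-keto thioester
Product: 20 C1,C10-epoxy ketone thioester
Conditions: t-BuOOH, DBU, CH2Cl2, −20 °C to 0 °C
Reagents that add atoms: tert-butyl hydroperoxide, CC(C)(C)OO
Why: Weitz–Scheffer nucleophilic epoxidation of the tetrasubstituted ene-1,4-dicarbonyl unit, in which the peroxide anion should add to C1 (β to the C9 ketone) anti to the pseudoaxial C5 acyloxy group (Felkin–Anh-type control), setting the C1–O bond trans to the C5 oxygen; the less electrophilic α-methylene lactone and the hindered thioester should not compete at low temperature.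

Step 14
Reactants: 20 C1,C10-epoxy ketone thioester
Product: 21 C1-hydroxy C9-ketone thioester
Conditions: SmI2, THF/MeOH, −78 °C
Reagents that add atoms: none
Why: SmI2 reduction of the α,β-epoxy ketone cleaves the Cα–O bond (C10–O) because the ketone is reduced far more easily than the thioester, leaving the C1 tertiary alcohol; the samarium enolate should be protonated at C10 from the face opposite the bulky samarium alkoxide on C1, placing the methyl cis to the C1 hydroxyl, and C10 remains correctable by equilibration as the α-carbon of the ketone.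

Step 15
Reactants: 21 C1-hydroxy C9-ketone thioester
Product: 22 CNP0283951.1 (target)
Conditions: (E)-MeCH=CHB(OH)2, Pd2(dba)3 (cat.), P(2-furyl)3, copper thiophene-2-carboxylate Cu(O2CC4H3S), THF, 45 °C
Reagents that add atoms: (E)-prop-1-enylboronic acid, C/C=C/B(O)O
Why: Liebeskind–Srogl acyl cross-coupling of the thioester with the alkenylboronic acid should give the (E)-enone with retention of alkene geometry under neutral conditions that spare the ketone, the lactone, the isovalerate and the tertiary alcohol.

**Compound list**

1 | 3,4-dibromofuran | Brc1cocc1Br | starting material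
2 | 3-bromo-4-methoxyfuran | COc1cocc1Br | intermediate
3 | ethyl 2-(4-methoxyfuran-3-yl)acetate | CCOC(=O)Cc1cocc1OC | intermediate
4 | ethyl (E)-3-methyl-4-oxobut-2-enoate | CCOC(=O)/C=C(C)/C=O | starting material
5 | ethyl 3-methyl-4-oxobutanoate (racemic) | CCOC(=O)CC(C)C=O | intermediate
6 | ethyl (E)-3-methyl-4-(triisopropylsilyloxy)but-3-enoate | CCOC(=O)C/C(C)=C/O[Si](C(C)C)(C(C)C)C(C)C | intermediate
7 | S-ethyl (E)-3-methyl-4-(triisopropylsilyloxy)but-3-enethioate | CCSC(=O)C/C(C)=C/O[Si](C(C)C)(C(C)C)C(C)C | intermediate
8 | S-ethyl (E)-2-diazo-3-methyl-4-(triisopropylsilyloxy)but-3-enethioate | CCSC(=O)C(=[N+]=[N-])/C(C)=C/O[Si](C(C)C)(C(C)C)C(C)C | intermediate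
9 | cis-divinylcyclopropane: 2-oxabicyclo[3.1.0]hex-3-ene with the carbene carbon C1 (COSEt and (E)-silyloxypropenyl, the latter on the face of the dihydrofuran ring) bridging C5 and C6 (OCH3), and CH2CO2Et on C7 | CCSC(=O)[C@]1(/C(C)=C/O[Si](C(C)C)(C(C)C)C(C)C)[C@H]2OC=C(CC(=O)OCC)[C@@]12OC | intermediate (not isolated)
10 | [4+3] adduct: 8-oxabicyclo[3.2.1]octa-2,6-diene with C5–O–C8 bridge, C1(COSEt)=C10(CH3), endo-OTIPS on C9, C6(OCH3)=C7(CH2CO2Et) | CCSC(=O)C1=C(C)[C@@H](O[Si](C(C)C)(C(C)C)C(C)C)[C@@H]2O[C@H]1C(OC)=C2CC(=O)OCC | intermediate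
11 | C6 ketone of 10 with the CH2CO2Et group endo on C7 | CCSC(=O)C1=C(C)[C@@H](O[Si](C(C)C)(C(C)C)C(C)C)[C@@H]2O[C@H]1C(=O)[C@@H]2CC(=O)OCC | intermediate (not isolated)
12 | C6 endo-alcohol (cis to the C7 side chain, trans to the bridge oxygen on C5) | CCSC(=O)C1=C(C)[C@@H](O[Si](C(C)C)(C(C)C)C(C)C)[C@@H]2O[C@H]1[C@H](O)[C@@H]2CC(=O)OCC | intermediate (not isolated)
13 | tricyclic lactone: cis-γ-lactone fused endo at C6/C7 of the oxygen-bridged cycloheptene, C9 endo-OTIPS, C1(COSEt)=C10(CH3) | CCSC(=O)C1=C(C)[C@@H](O[Si](C(C)C)(C(C)C)C(C)C)[C@@H]2O[C@H]1[C@@H]3OC(=O)C[C@H]23 | intermediate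
14 | monocyclic cyclohepta-diene: C5–OTMS (trans to the lactone oxygen on C6), cis-fused lactone at C6/C7, C8=C9(OTIPS), C10(CH3)=C1(COSEt) | CCSC(=O)C1=C(C)C(O[Si](C(C)C)(C(C)C)C(C)C)=C[C@H]2CC(=O)O[C@H]2[C@@H]1O[Si](C)(C)C | intermediate
15 | Mannich base of 14 (CH2NMe2 on C11, configuration at C11 not defined and lost later) | CCSC(=O)C1=C(C)C(O[Si](C(C)C)(C(C)C)C(C)C)=C[C@H]2C(CN(C)C)C(=O)O[C@H]2[C@@H]1O[Si](C)(C)C | intermediate (not isolated)
16 | trimethylammonium iodide of 15 | CCSC(=O)C1=C(C)C(O[Si](C(C)C)(C(C)C)C(C)C)=C[C@H]2C(C[N+](C)(C)C)C(=O)O[C@H]2[C@@H]1O[Si](C)(C)C.[I-] | intermediate (not isolated)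
17 | α-methylene lactone analogue of 14 | CCSC(=O)C1=C(C)C(O[Si](C(C)C)(C(C)C)C(C)C)=C[C@H]2C(=C)C(=O)O[C@H]2[C@@H]1O[Si](C)(C)C | intermediate
18 | C5-hydroxy ene-keto thioester: C9 ketone, C10(CH3)=C1(COSEt), C8H2, cis α-methylene lactone, C5–OH trans to the lactone oxygen | CCSC(=O)C1=C(C)C(=O)C[C@H]2C(=C)C(=O)O[C@H]2[C@@H]1O | intermediate
19 | C5 isovalerate of 18 | CCSC(=O)C1=C(C)C(=O)C[C@H]2C(=C)C(=O)O[C@H]2[C@@H]1OC(=O)CC(C)C | intermediate
20 | C1,C10-epoxide of 19, epoxide oxygen trans to the C5 acyloxy group | CCSC(=O)[C@]12O[C@@]1(C)C(=O)C[C@H]3C(=C)C(=O)O[C@H]3[C@@H]2OC(=O)CC(C)C | intermediate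
21 | β-hydroxy ketone thioester: C1–OH trans to C5–O, C10–CH3 cis to C1–OH | CCSC(=O)[C@]1(O)[C@@H](C)C(=O)C[C@H]2C(=C)C(=O)O[C@H]2[C@@H]1OC(=O)CC(C)C | intermediate
22 | CNP0283951.1 | C=C1C(=O)O[C@@H]2[C@H]1CC(=O)[C@H](C)[C@@](O)(C(=O)/C=C/C)[C@H]2OC(=O)CC(C)C | target

**Step count and risks**

Total number of steps: 15 (steps 1–2 furan branch, steps 3–6 diazo branch, steps 7–15 common line).
Longest linear sequence: 13 steps (4 to 22, steps 3–15).

Steps most likely to fail:

1. Step 9 (Proposed new method). The amine may remove a proton of the C10 methyl instead of the C9 proton, or the elimination may stall because the breaking C8–O bond overlaps poorly with the dienolate π-system in the rigid bicycle. Fallback (reductive instead of eliminative opening): starting from 13, Bu4NF/AcOH in THF removes the silyl group to give the C9 alcohol F1. Dess–Martin periodinane oxidises it to the bicyclic C9 ketone F2. SmI2 in THF/MeOH at −78 °C then cleaves the C8–O bond α to this ketone, as is known for oxygen-bridged cycloheptenones from oxidopyrylium cycloadditions, to give the monocyclic hydroxy enone F3. Silylation with TMSCl/imidazole gives its C5 trimethylsilyl ether F4, and TIPSOTf/Et3N enolises the C9 ketone towards C8, which brings the material back to the route at 14.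

2. Step 7. Regiocontrol between the two furan α-carbons may be lost, the carbene may be diverted into C–H insertion at the activated side-chain CH2 or into zwitterionic [3+2] closure, and the enantioface selection may be insufficient. Fallback (cycloaddition before side-chain attachment): starting from 2 and 8, the same rhodium-catalysed reaction is run on the bromofuran, which has no side-chain C–H bonds and a deactivated α-carbon next to bromine, to give the bromo cycloadduct F5. A Migita–Kosugi–Stille coupling of its vinyl bromide with ethyl (tributylstannyl)acetate (PdCl2[P(o-tol)3]2, ZnBr2, DMF, 80 °C; the thioester is inert in the absence of copper) then installs the CH2CO2Et group and returns to the route at 10.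

3. Step 13. The peroxide anion may attack from the face syn to the C5 ester, or at the thioester carbonyl or the α-methylene lactone instead of C1. Fallback (hydroxyl-directed electrophilic epoxidation): starting from 19, Luche reduction (NaBH4, CeCl3·7H2O, MeOH, −78 °C) gives the C9 allylic alcohols, of which the epimer with the hydroxyl trans to the C5 acyloxy group, the C9 allylic alcohol F6, is separated (the other epimer is reoxidised to 19 with Dess–Martin periodinane). VO(acac)2/t-BuOOH in CH2Cl2 epoxidises C10=C1 syn to this hydroxyl to give the epoxy alcohol F7, and Dess–Martin periodinane restores the C9 ketone, returning to the route at 20.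

Further compounds
F1 | step 9 | C9 alcohol of 13 (silyl group removed) | CCSC(=O)C1=C(C)[C@@H](O)[C@@H]2O[C@H]1[C@@H]3OC(=O)C[C@H]23
F2 | step 9 | bicyclic C9 ketone | CCSC(=O)C1=C(C)C(=O)[C@@H]2O[C@H]1[C@@H]3OC(=O)C[C@H]23
F3 | step 9 | monocyclic C5-hydroxy ene-keto thioester with saturated lactone | CCSC(=O)C1=C(C)C(=O)C[C@H]2CC(=O)O[C@H]2[C@@H]1O
F4 | step 9 | C5 trimethylsilyl ether of F3 | CCSC(=O)C1=C(C)C(=O)C[C@H]2CC(=O)O[C@H]2[C@@H]1O[Si](C)(C)C
F5 | step 7 | bromo cycloadduct (10 with Br on C7 in place of CH2CO2Et) | CCSC(=O)C1=C(C)[C@@H](O[Si](C(C)C)(C(C)C)C(C)C)[C@@H]2O[C@H]1C(OC)=C2Br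
F6 | step 13 | C9 allylic alcohol of 19, hydroxyl trans to the C5 acyloxy group | CCSC(=O)C1=C(C)[C@@H](O)C[C@H]2C(=C)C(=O)O[C@H]2[C@@H]1OC(=O)CC(C)C
F7 | step 13 | C1,C10-epoxy C9-alcohol, epoxide syn to the C9 hydroxyl | CCSC(=O)[C@]12O[C@@]1(C)[C@@H](O)C[C@H]3C(=C)C(=O)O[C@H]3[C@@H]2OC(=O)CC(C)C
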